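**Plan**
- Retrosynthetic cuts, in order: the two benzyl ethers; the C4–aryl bond to the acylphloroglucinol (retro-Friedel–Crafts, the presumed biogenetic union of a flavan C4 cation with the acylphloroglucinol); the pyran ring across O1–C2 and C3–C4 (retro oxa-[4+2]); the aryl–CO bond of the ketone.
- Feature used: C4 is benzylic on ring A, ortho to O1 (on C8a) and para to the C7 oxygen. O1–C8a=C4a–C4 is therefore a latent o-quinone methide at the aldehyde oxidation level, C2=C3 with its aryl group is a 4-vinylphenol, and the same C4 later ionises to a doubly oxygen-stabilised benzylic cation.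
- Forward: the four benzene rings are bought; phloroglucinol is acylated; the pyran ring, the only ring made, is closed by a catalytic asymmetric oxa-Diels–Alder reaction that leaves a methoxy group on C4 as helper; the helper is exchanged for the acylphloroglucinol; hydrogenolysis ends the route.
- Stereochemistry: C2 (S) comes from the chiral Brønsted acid in the cycloaddition. C4 (R) comes from substrate control, by axial attack on the chroman-4-ylium ion trans to the equatorial C2 aryl group (2,4-trans). The C4–OMe centre of the cycloadduct is erased.

Key step: step 2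

Assumption: 9-phenylnonanoic acid and 4-(benzyloxy)styrene are taken as catalogue compounds.
Assumption: the catalyst is used as the enantiomer that delivers the 2S series in step 2.

**Step 1**
Reactants: 1 phloroglucinol (benzene-1,3,5-triol); 2 9-phenylnonanoic acid
Product: 3 9-phenyl-1-(2,4,6-trihydroxyphenyl)nonan-1-one
Conditions: BF3·OEt2 (promoter and solvent), 90 °C; aq. NaOAc work-up
Reagents that add atoms: none
Why: Friedel–Crafts C-acylation of phloroglucinol by the BF3-activated carboxylic acid; the new ketone deactivates the ring, so the reaction should stop at the mono-acyl stage; no stereocentre is formed.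

**Step 2**
Reactants: 4 4-(benzyloxy)-2-hydroxybenzaldehyde; 5 4-(benzyloxy)styrene
Product: 8 (2S,4S)-7-(benzyloxy)-2-[4-(benzyloxy)phenyl]-4-methoxy-3,4-dihydro-2H-chromene, via dimethyl acetal 6 (not isolated), via methoxy-o-quinone methide 7 (not isolated)
Conditions: HC(OMe)3 (1.5 equiv), 5 (2 equiv, slow addition), 3,3'-bis(2,4,6-triisopropylphenyl)-BINOL N-triflylphosphoramide (5 mol %, its enantiomer chosen for 2S), 5 Å MS, toluene, −40 → −20 °C
Reagents that add atoms: trimethyl orthoformate, COC(OC)OC
Why: Proposed new method: the acid converts 4 with the orthoformate into acetal 6, which loses methanol to the methoxy-o-quinone methide 7 held on the chiral N-triflylphosphoramide as a hydrogen-bonded ion pair, and the electron-poor heterodiene O1=C8a–C4a=C4 of 7 adds across the C2=C3 bond of styrene 5 (inverse-electron-demand oxa-Diels–Alder reaction), the closest known reaction types being the racemic Lewis-acid-catalysed three-component chroman synthesis from salicylaldehydes, orthoformates and styrenes, the chiral N-triflylphosphoramide-catalysed [4+2] cycloaddition of 4-aryl o-quinone methides with unactivated styrenes, and the intramolecular [4+2] cycloaddition of alkoxy-o-quinone methides under confined chiral acids. The pyran ring closes in a concerted, asynchronous [4+2] mode in which the C3–C4 bond runs ahead of the O1–C2 bond. C2 is set by the catalyst, whose anion is bound at O1, the atom that becomes attached to C2, and screens one face of the planar heterodiene so that 5 should add from the open face to give the 2S series. C4 follows from the E geometry of 7 and the endo position of the aryl group (2,4-cis), but it is a helper centre that step 3 erases. The step needs head-to-tail regioselectivity, secured by the polarity of 7 (electrophilic C4, nucleophilic O1) matched to the nucleophilic CH2 terminus of 5, and it needs 7 to take up 5 faster than 5 oligomerises, secured by a weak confined acid, low temperature and slow addition of 5.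

**Step 3**
Reactants: 8 (2S,4S)-7-(benzyloxy)-2-[4-(benzyloxy)phenyl]-4-methoxy-3,4-dihydro-2H-chromene; 3 9-phenyl-1-(2,4,6-trihydroxyphenyl)nonan-1-one
Product: 10 1-{3-[(2S,4R)-7-(benzyloxy)-2-[4-(benzyloxy)phenyl]-3,4-dihydro-2H-chromen-4-yl]-2,4,6-trihydroxyphenyl}-9-phenylnonan-1-one, via chroman-4-ylium ion 9 (not isolated)
Conditions: 3 (3 equiv), BF3·OEt2 (30 mol %), CH2Cl2/EtOAc 9:1, −40 → −10 °C
Reagents that add atoms: none
Why: SN1 Friedel–Crafts alkylation: the Lewis acid ionises the benzylic C4–OMe bond to cation 9 (stabilised by O1 ortho and the C7 benzyloxy group para), which is captured at one of the two equivalent free ring positions of 3; attack should occur axially on the half-chair cation on the face trans to the equatorial C2 aryl group, which sets C4 as R (2,4-trans) and leaves C2 untouched.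

**Step 4**
Reactants: 10 1-{3-[(2S,4R)-7-(benzyloxy)-2-[4-(benzyloxy)phenyl]-3,4-dihydro-2H-chromen-4-yl]-2,4,6-trihydroxyphenyl}-9-phenylnonan-1-one
Product: 11 (+)-myristinin D
Conditions: H2 (1 atm), 10% Pd/C, EtOAc/MeOH, rt
Reagents that add atoms: none
Why: Hydrogenolysis of the two benzyl aryl ethers; the hydrogen-bonded, electron-rich aryl ketone and the cyclic benzylic ether should be inert under neutral conditions at 1 atm, and no stereocentre is affected.

**Compound list**
1 | phloroglucinol (benzene-1,3,5-triol) | Oc1cc(O)cc(O)c1 | starting material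
2 | 9-phenylnonanoic acid | OC(=O)CCCCCCCCc1ccccc1 | starting material
3 | 9-phenyl-1-(2,4,6-trihydroxyphenyl)nonan-1-one | O=C(CCCCCCCCc1ccccc1)c1c(O)cc(O)cc1O | intermediate
4 | 4-(benzyloxy)-2-hydroxybenzaldehyde | O=Cc1ccc(OCc2ccccc2)cc1O | starting material
5 | 4-(benzyloxy)styrene (1-(benzyloxy)-4-ethenylbenzene) | C=Cc1ccc(OCc2ccccc2)cc1 | starting material
6 | 5-(benzyloxy)-2-(dimethoxymethyl)phenol (dimethyl acetal, formed in the flask in step 2) | COC(OC)c1ccc(OCc2ccccc2)cc1O | intermediate
7 | (6E)-3-(benzyloxy)-6-(methoxymethylidene)cyclohexa-2,4-dien-1-one (methoxy-o-quinone methide, formed in the flask in step 2) | O=C1C=C(OCc2ccccc2)C=C/C1=C\OC | intermediate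
8 | (2S,4S)-7-(benzyloxy)-2-[4-(benzyloxy)phenyl]-4-methoxy-3,4-dihydro-2H-chromene | CO[C@H]1C[C@@H](c2ccc(OCc3ccccc3)cc2)Oc2cc(OCc3ccccc3)ccc21 | intermediate
9 | (2S)-7-(benzyloxy)-2-[4-(benzyloxy)phenyl]-3,4-dihydro-2H-chromen-4-ylium (chroman-4-ylium ion, formed in the flask in step 3) | [CH+]1C[C@@H](c2ccc(OCc3ccccc3)cc2)Oc2cc(OCc3ccccc3)ccc21 | intermediate
10 | 1-{3-[(2S,4R)-7-(benzyloxy)-2-[4-(benzyloxy)phenyl]-3,4-dihydro-2H-chromen-4-yl]-2,4,6-trihydroxyphenyl}-9-phenylnonan-1-one | O=C(CCCCCCCCc1ccccc1)c1c(O)cc(O)c([C@@H]2C[C@@H](c3ccc(OCc4ccccc4)cc3)Oc3cc(OCc4ccccc4)ccc32)c1O | intermediate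
11 | (+)-myristinin D, 1-{2,4,6-trihydroxy-3-[(2S,4R)-7-hydroxy-2-(4-hydroxyphenyl)-3,4-dihydro-2H-chromen-4-yl]phenyl}-9-phenylnonan-1-one | O=C(CCCCCCCCc1ccccc1)c1c(O)cc(O)c([C@@H]2C[C@@H](c3ccc(O)cc3)Oc3cc(O)ccc32)c1O | target

**Step count and risks**
Total steps: 4. Longest linear sequence: 3 steps (4 → 8 → 10 → 11, or equally 1 → 3 → 10 → 11).

Steps most likely to fail:

1. Step 2 (Proposed new method). The chiral acid may discriminate the faces of an o-quinone methide that carries only a methoxy group on C4 too weakly. The electron-rich styrene may undergo acid-initiated cationic oligomerisation. The product may re-ionise at C4 and take up a second styrene.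

2. Step 3. Facial selectivity at C4 may be incomplete. Capture by the acyl-deactivated ring may be slow enough to allow elimination to the flav-3-ene and self-alkylation on ring A. The acid may open the C2–O1 bond with loss of the C2 configuration. The fallback sets out from 8 and 1 and comes back at 10; it reverses the order of the two C–C bond formations. Under the same catalytic Lewis acid at lower temperature, 8 is captured by an excess of the far more nucleophilic parent phloroglucinol 1 to give the flavanyl-phloroglucinol F1. Acid 2 is converted with oxalyl chloride (cat. DMF, CH2Cl2) into 9-phenylnonanoyl chloride F2. Friedel–Crafts acylation of F1 with F2 (AlCl3, CH2Cl2/PhNO2, 0 °C) at one of the two equivalent free positions of the trihydroxyphenyl ring should give 10.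

3. Step 4. Palladium may hydrogenolyse the benzylic C2–O1 bond (ring opening to a 1,3-diarylpropane) or reduce the aryl ketone. The fallback sets out from 10 and comes back at 11 and makes no new compound. The benzyl ethers are cleaved without reduction by BCl3 in CH2Cl2 at −78 °C, with pentamethylbenzene as scavenger for the benzyl cation.

**Further compounds**
F1 | step 3 | 2-{(2S,4R)-7-(benzyloxy)-2-[4-(benzyloxy)phenyl]-3,4-dihydro-2H-chromen-4-yl}benzene-1,3,5-triol | Oc1cc(O)c([C@@H]2C[C@@H](c3ccc(OCc4ccccc4)cc3)Oc3cc(OCc4ccccc4)ccc32)c(O)c1
F2 | step 3 | 9-phenylnonanoyl chloride | O=C(Cl)CCCCCCCCc1ccccc1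
F0 | step 4 | none | none
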